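The route rests on disconnecting the dihydropyran ring fused to ring B (O1, C2, C3, C4, C4a, C8a of the 2,2-dimethylchroman-6-yl unit) to an aryl 1,1-dimethylpropargyl ether, while the dihydrochalcone is carried as commercial naringenin, whose ring C (absent from the target) masks one ortho-hydroxyl of ring A and is cleaved last. The key step, a thermal propargyl Claisen/[1,5]-H shift/oxa-6π cascade, makes C4–C4a and closes O1–C2 in one operation; it exploits that O1 is para to the C6 chain, so both ortho carbons are equivalent, and that C2 is gem-dimethylated. Its precursor is the ring A-annulated flavanone bearing a 4'-O–CMe2–C≡CH ether. One alkaline hydrogenation then opens ring C and saturates three alkenes.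

Key step: step 4

Assumption (chemistry): racemic naringenin is used; its only stereocentre (the benzylic carbon of ring C) is destroyed in step 5 and the target is achiral, so all intermediates are racemates and their SMILES carry no descriptor at that carbon. Ring A is the phloroglucinol-derived benzene ring, ring B the para-oxygenated phenyl ring, ring C the pyranone ring of the flavanone.

Step 1
Reactants: 1 (±)-naringenin; 2 3-chloro-3-methylbut-1-yne
Product: 3 rac-5-hydroxy-2-(4-hydroxyphenyl)-7-[(2-methylbut-3-yn-2-yl)oxy]chroman-4-one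
Conditions: 2 (1.1 equiv), DBU (1.05 equiv), CuCl2·2H2O (cat.), MeCN, 0 °C to rt
Reagents that add atoms: none
Why: Copper-catalysed propargylic O-alkylation (substitution through a copper allenylidene from the tertiary chloride) should be selective because 7-OH, para to the C4 carbonyl, is by far the most acidic phenol and the only one ionised by one equivalent of DBU, while 5-OH is chelated.

Step 2
Reactants: 3 rac-5-hydroxy-2-(4-hydroxyphenyl)-7-[(2-methylbut-3-yn-2-yl)oxy]chroman-4-one
Product: 7 rac-5-hydroxy-8-(4-hydroxyphenyl)-2,2-dimethyl-7,8-dihydro-2H,6H-pyrano[3,2-g]chromen-6-one, via ring A allenyl dienone 4 (not isolated), via ring A allenylphenol 5 (not isolated), via ring A o-quinone methide 6 (not isolated)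
Conditions: N,N-diethylaniline, 190 °C, argon
Reagents that add atoms: none
Why: Aromatic propargyl Claisen rearrangement to C6 (the ortho carbon favoured by the bond fixation of the chelated 5-OH), enolisation, [1,5]-H shift from O7–H and oxa-6π-electrocyclisation through O7 should give the linear chromene, and any angular isomer from migration to C8 would lead to the same ring A pattern once ring C is opened.

Step 3
Reactants: 7 rac-5-hydroxy-8-(4-hydroxyphenyl)-2,2-dimethyl-7,8-dihydro-2H,6H-pyrano[3,2-g]chromen-6-one; 2 3-chloro-3-methylbut-1-yne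
Product: 8 rac-5-hydroxy-2,2-dimethyl-8-{4-[(2-methylbut-3-yn-2-yl)oxy]phenyl}-7,8-dihydro-2H,6H-pyrano[3,2-g]chromen-6-one
Conditions: 2 (1.5 equiv), DBU (1.3 equiv), CuCl2·2H2O (cat.), MeCN, 0 °C to rt
Reagents that add atoms: none
Why: The same copper-catalysed propargylic O-alkylation now has only the ring B phenol to address, since 5-OH is locked in the chelate with C4=O and is flanked by two substituted carbons.

Step 4
Reactants: 8 rac-5-hydroxy-2,2-dimethyl-8-{4-[(2-methylbut-3-yn-2-yl)oxy]phenyl}-7,8-dihydro-2H,6H-pyrano[3,2-g]chromen-6-one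
Product: 12 rac-8-(2,2-dimethyl-2H-chromen-6-yl)-5-hydroxy-2,2-dimethyl-7,8-dihydro-2H,6H-pyrano[3,2-g]chromen-6-one, via ring B allenyl dienone 9 (not isolated), via ring B allenylphenol 10 (not isolated), via ring B o-quinone methide 11 (not isolated)
Conditions: N,N-diethylaniline, 190 °C, argon
Reagents that add atoms: none
Why: Heating induces the aromatic propargyl Claisen [3,3] shift of the ring B ether from oxygen to one ortho carbon (the future C4a), giving allenyl dienone 9, which enolises to allenylphenol 10; a [1,5]-H shift from the phenolic O–H to the central allene carbon gives (Z)-o-quinone methide 11, which closes by thermal oxa-6π-electrocyclisation. The closest known reaction type is the thermal rearrangement of aryl 1,1-dimethylpropargyl ethers to 2,2-dimethyl-2H-chromenes. The pyran ring on ring B, the last ring of the skeleton, is closed in the 6π-electrocyclic mode by O1–C2 bond formation after C4–C4a has been made in the sigmatropic step. No stereocentre is created, since C2 carries two methyl groups and C3=C4 is a ring cis-alkene that step 5 saturates. The selectivity needed is secured by the substrate: the benzylic carbon of ring C sits para to the ether oxygen, so the two ortho carbons are equivalent and para migration is blocked, the only hydroxyl next to the allene is the ring B phenol, and the chelated 5-OH and the ring A chromene are spectators. The gem-dimethyl group accelerates the [3,3] shift, and any reversible thermal opening of ring C is harmless because that ring is cleaved in step 5.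

Step 5
Reactants: 12 rac-8-(2,2-dimethyl-2H-chromen-6-yl)-5-hydroxy-2,2-dimethyl-7,8-dihydro-2H,6H-pyrano[3,2-g]chromen-6-one
Product: 14 1-(5,7-dihydroxy-2,2-dimethylchroman-6-yl)-3-(2,2-dimethylchroman-6-yl)propan-1-one, via chalcone 13 (not isolated)
Conditions: H2 (1 atm), 10% Pd/C, KOH (aq. 2 M)/EtOH, rt; then HCl (aq.) to pH 3
Reagents that add atoms: none
Why: In aqueous-ethanolic KOH the 5-hydroxyflavanone opens by retro-oxa-Michael (E1cB) reaction to chalcone phenolate 13, whose enone C=C and the two chromene C=C bonds are saturated by heterogeneous catalytic hydrogenation (the alkaline flavanone-to-dihydrochalcone hydrogenation), while the aryl ketone flanked by two phenolates resists reduction and acidification should deliver the target.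

Compound list
1 | (±)-naringenin, rac-5,7-dihydroxy-2-(4-hydroxyphenyl)chroman-4-one | O=C1CC(c2ccc(O)cc2)Oc2cc(O)cc(O)c12 | starting material
2 | 3-chloro-3-methylbut-1-yne | CC(C)(Cl)C#C | starting material
3 | rac-5-hydroxy-2-(4-hydroxyphenyl)-7-[(2-methylbut-3-yn-2-yl)oxy]chroman-4-one | O=C1CC(c2ccc(O)cc2)Oc2cc(OC(C)(C)C#C)cc(O)c12 | intermediate
4 | ring A allenyl dienone, rac-5-hydroxy-2-(4-hydroxyphenyl)-6-(3-methylbuta-1,2-dien-1-yl)-2,3-dihydro-4H-chromene-4,7(6H)-dione (transient, both configurations at C6, not isolated) | O=C1CC(c2ccc(O)cc2)OC2=CC(=O)C(C=C=C(C)C)C(O)=C12 | intermediate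
5 | ring A allenylphenol, rac-5,7-dihydroxy-2-(4-hydroxyphenyl)-6-(3-methylbuta-1,2-dien-1-yl)chroman-4-one (not isolated) | O=C1CC(c2ccc(O)cc2)Oc2cc(O)c(C=C=C(C)C)c(O)c12 | intermediate
6 | ring A o-quinone methide, rac-(6Z)-5-hydroxy-2-(4-hydroxyphenyl)-6-(3-methylbut-2-en-1-ylidene)-2,3-dihydro-4H-chromene-4,7(6H)-dione (not isolated) | O=C1CC(c2ccc(O)cc2)OC2=CC(=O)/C(=C\C=C(C)C)C(O)=C12 | intermediate
7 | rac-5-hydroxy-8-(4-hydroxyphenyl)-2,2-dimethyl-7,8-dihydro-2H,6H-pyrano[3,2-g]chromen-6-one (linear pyranoflavanone) | O=C1CC(c2ccc(O)cc2)Oc2cc3OC(C)(C)C=Cc3c(O)c12 | intermediate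
8 | rac-5-hydroxy-2,2-dimethyl-8-{4-[(2-methylbut-3-yn-2-yl)oxy]phenyl}-7,8-dihydro-2H,6H-pyrano[3,2-g]chromen-6-one | O=C1CC(c2ccc(OC(C)(C)C#C)cc2)Oc2cc3OC(C)(C)C=Cc3c(O)c12 | intermediate
9 | ring B allenyl dienone, rac-5-hydroxy-2,2-dimethyl-8-[3-(3-methylbuta-1,2-dien-1-yl)-4-oxocyclohexa-1,5-dien-1-yl]-7,8-dihydro-2H,6H-pyrano[3,2-g]chromen-6-one (transient, both configurations at the new sp3 carbon, not isolated) | O=C1CC(C4=CC(C=C=C(C)C)C(=O)C=C4)Oc2cc3OC(C)(C)C=Cc3c(O)c12 | intermediate
10 | ring B allenylphenol, rac-5-hydroxy-8-[4-hydroxy-3-(3-methylbuta-1,2-dien-1-yl)phenyl]-2,2-dimethyl-7,8-dihydro-2H,6H-pyrano[3,2-g]chromen-6-one (not isolated) | O=C1CC(c2ccc(O)c(C=C=C(C)C)c2)Oc2cc3OC(C)(C)C=Cc3c(O)c12 | intermediate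
11 | ring B o-quinone methide, rac-5-hydroxy-2,2-dimethyl-8-[(3Z)-3-(3-methylbut-2-en-1-ylidene)-4-oxocyclohexa-1,5-dien-1-yl]-7,8-dihydro-2H,6H-pyrano[3,2-g]chromen-6-one (not isolated) | O=C1CC(C4C=CC(=O)/C(=C\C=C(C)C)C=4)Oc2cc3OC(C)(C)C=Cc3c(O)c12 | intermediate
12 | rac-8-(2,2-dimethyl-2H-chromen-6-yl)-5-hydroxy-2,2-dimethyl-7,8-dihydro-2H,6H-pyrano[3,2-g]chromen-6-one | O=C1CC(c2ccc3OC(C)(C)C=Cc3c2)Oc2cc3OC(C)(C)C=Cc3c(O)c12 | intermediate
13 | (E)-1-(5,7-dihydroxy-2,2-dimethyl-2H-chromen-6-yl)-3-(2,2-dimethyl-2H-chromen-6-yl)prop-2-en-1-one (chalcone, present as its potassium phenolate, not isolated) | O=C(/C=C/c1ccc2OC(C)(C)C=Cc2c1)c1c(O)cc2OC(C)(C)C=Cc2c1O | intermediate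
14 | 1-(5,7-dihydroxy-2,2-dimethylchroman-6-yl)-3-(2,2-dimethylchroman-6-yl)propan-1-one (achiral) | CC1(C)CCc2cc(CCC(=O)c3c(O)cc4c(c3O)CCC(C)(C)O4)ccc2O1 | target

Total step count: 5
Longest linear sequence: 5 steps (1 → 3 → 7 → 8 → 12 → 14)

Steps most likely to fail

Step 4. At 190 °C the tertiary propargyl ether may fragment by elimination back to the phenol, or the allene and quinone methide intermediates may oligomerise faster than they electrocyclise. The fallback sets out from phenol 7 and builds the ring B pyran by a different bond construction: an ortho-directed condensation with 3-methylbut-2-enal (CC(C)=CC=O) mediated by PhB(OH)2 (AcOH cat., toluene, reflux with azeotropic removal of water). The aryl borate should deliver the aldehyde to the ortho carbon of ring B and give the cyclic boronate rac-5-hydroxy-2,2-dimethyl-8-[4-(2-methylprop-1-en-1-yl)-2-phenyl-4H-1,3,2-benzodioxaborinin-6-yl]-7,8-dihydro-2H,6H-pyrano[3,2-g]chromen-6-one F1. On heating, this should fragment to o-quinone methide 11, which electrocyclises to 12, where the route continues with step 5. Ring B is the only phenol of 7 with a free ortho C–H, since both carbons next to the chelated 5-OH are substituted.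

Step 1. Over-alkylation at the ring B phenol, or slow substitution with competing elimination of the tertiary chloride, may erode the mono-ether. The fallback sets out from 1 and avoids O-alkylation altogether: condensation of the nucleophilic ring A with 3-methylbut-2-enal (CC(C)=CC=O) under ethylenediammonium diacetate catalysis (toluene, reflux). The aldol-type adduct rac-5,7-dihydroxy-6-(1-hydroxy-3-methylbut-2-en-1-yl)-2-(4-hydroxyphenyl)chroman-4-one F2 should dehydrate to o-quinone methide 6 and electrocyclise, so the route is rejoined at 7 and step 2 is bypassed as well. The ring B phenol is not nucleophilic enough to react under these conditions, and attack at C8 instead of C6 would again converge after ring C opening.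

Step 5. In strong alkali the chalcone phenolate may undergo retro-aldol cleavage, or ring opening may lag so that only the chromene alkenes are reduced. The fallback sets out from 12 and replaces base-mediated opening by neutral C–O hydrogenolysis. Hydrogenation (H2, Pd/C, EtOAc, rt) should first give rac-8-(2,2-dimethylchroman-6-yl)-5-hydroxy-2,2-dimethyl-3,4,7,8-tetrahydro-2H,6H-pyrano[3,2-g]chromen-6-one F3. Catalytic transfer hydrogenolysis of its benzylic C–O bond in ring C (Pd/C, HCO2NH4, MeOH, reflux) should then return to the route at 14.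

Further compounds
F1 | step 4 | rac-5-hydroxy-2,2-dimethyl-8-[4-(2-methylprop-1-en-1-yl)-2-phenyl-4H-1,3,2-benzodioxaborinin-6-yl]-7,8-dihydro-2H,6H-pyrano[3,2-g]chromen-6-one | O=C1CC(c2ccc3OB(c4ccccc4)OC(C=C(C)C)c3c2)Oc2cc3OC(C)(C)C=Cc3c(O)c12
F2 | step 1 | rac-5,7-dihydroxy-6-(1-hydroxy-3-methylbut-2-en-1-yl)-2-(4-hydroxyphenyl)chroman-4-one | O=C1CC(c2ccc(O)cc2)Oc2cc(O)c(C(O)C=C(C)C)c(O)c12
F3 | step 5 | rac-8-(2,2-dimethylchroman-6-yl)-5-hydroxy-2,2-dimethyl-3,4,7,8-tetrahydro-2H,6H-pyrano[3,2-g]chromen-6-one | O=C1CC(c2ccc3OC(C)(C)CCc3c2)Oc2cc3OC(C)(C)CCc3c(O)c12
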